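**Retrosynthetic overview**
1. Target 10 ⇒ 2β‑hydroxy‑3‑ketone 9 (ketone reduction sets C3) ⇒ enone δ‑lactone 7 (enolate hydroxylation makes the C2–O bond).
2. 7 ⇒ α‑acyloxy cyclopropyl ketone 6 by the key C20–O bond formation: a ring‑opening 1,3‑acyloxy shift that turns the 19→2 γ‑lactone into the 19→20 δ‑lactone.
3. 6 ⇒ cyclopropane diol diacid 4 (relactonisation, oxidation) ⇒ allylic diol diacid 3 (hydroxyl‑directed cyclopropanation brings in C20 on the α‑face).
4. 3 ⇒ 13‑deoxygibberellic acid (1) by base‑induced lactone transposition and hydrolysis.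
5. Ring order: rings A–D come intact from 1; the C1–C10–C20 cyclopropane is made first, then the δ‑lactone ring (key step); the cis‑diol is set last.

Assumption: 13‑deoxygibberellic acid (1), the 1,2‑unsaturated 13‑deoxy fermentation gibberellin of the commercial two‑component gibberellin plant‑growth regulator, is taken as a cheap commercial starting material; gibberellin numbering is used, α being the ring‑A face that carries C19 and C20.

**Route**

Step 1
Reactants: 1 gibberellin lactone acid (13-deoxygibberellic acid)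
Product: 3 seco diol diacid (2α,3β-dihydroxy-1(10),16-diene-7,19-dioic acid), via iso-lactone 2 (not isolated)
Conditions: 0.5 M aq NaOH (5 equiv), 20 °C, 12 h, then 45 °C, 2 h; 1 M HCl to pH 3 at 0 °C, EtOAc
Reagents that add atoms: water, O (delivered as hydroxide from NaOH, [Na+].[OH-])
Why: Base‑induced allylic lactone transposition (the gibberellic acid → iso‑gibberellic acid isomerisation, anti‑SN2′ via the 2β,3β‑epoxy carboxylate) puts the lactone oxygen on C2α, and saponification by acyl–oxygen cleavage then frees the 2α‑allylic alcohol with C2 and C3 unchanged.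

Step 2
Reactants: 3 seco diol diacid (2α,3β-dihydroxy-1(10),16-diene-7,19-dioic acid)
Product: 4 cyclopropane diol diacid (1α,10α-methano-2α,3β-dihydroxy-16-ene-7,19-dioic acid)
Conditions: Et2Zn (5 equiv), CH2Cl2–DME, −20 °C; CH2I2 (3 equiv), −20 → 0 °C; 1 M HCl to pH 3 at 0 °C
Reagents that add atoms: diiodomethane, ICI
Why: Hydroxyl‑directed Simmons–Smith (Furukawa) cyclopropanation, in which the zinc alkoxide of the allylic 2α‑OH delivers CH2 to the α‑face of C1=C10 syn to itself, sets C10 (C20 α, cis to C19) and C1 and leaves the undirected 16‑ene alone.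

Step 3
Reactants: 4 cyclopropane diol diacid (1α,10α-methano-2α,3β-dihydroxy-16-ene-7,19-dioic acid)
Product: 6 cyclopropyl keto γ-lactone acid (1α,10α-methano-3-oxo-16-ene 19→2α γ-lactone 7-acid), via hydroxy γ-lactone 5 (not isolated)
Conditions: PPTS (0.1 equiv), 4 Å MS, ClCH2CH2Cl, 60 °C; cool to 20 °C, Dess–Martin periodinane (1.5 equiv)
Reagents that add atoms: none
Why: Mild acid‑catalysed lactonisation of the syn‑1,3‑diaxial 2α‑OH/19‑CO2H pair (the only hydroxy acid pair that can close) masks the 2α‑oxygen, so the Dess–Martin oxidation added to the same flask touches only the 3β‑OH; no stereocentre is changed.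

Step 4
Reactants: 6 cyclopropyl keto γ-lactone acid (1α,10α-methano-3-oxo-16-ene 19→2α γ-lactone 7-acid)
Product: 7 enone δ-lactone acid (3-oxo-1,16-diene 19→20 δ-lactone 7-acid)
Conditions: MgI2 (0.3 equiv), PhMe–MeCN 4:1, 60 °C
Reagents that add atoms: none
Why: Proposed new method: a strain‑release homo‑[3,3] acyloxy shift across a cyclopropylcarbinyl ester, in which the lactone carbonyl oxygen bonds to the cyclopropane CH2 (C20) on the α‑face while the C1–C20 σ‑bond and the α‑keto C2–O bond break to leave the C1=C2 enone, either in one six‑membered six‑electron array or by iodide relay (SN2 at C2 from the open β‑face to the 2β‑iodo ketone, then anti homo‑SN2′ closure of the freed 19‑carboxylate on C20), with magnesium chelation of the α‑acyloxy ketone helping the carboxylate leave; no α‑keto cation can form at C2 and quaternary C10 has no accessible backside, so only C20 is attacked, ring enlargement is excluded and C10 keeps its configuration, the driving force being release of cyclopropane and bridged γ‑lactone strain plus enone conjugation; closest known reaction types are the [3,3] allylic ester (1,3‑acyloxy) transposition, the cyclopropylcarbinyl→homoallyl rearrangement and MgI2‑promoted iodide opening of activated cyclopropanes.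

Step 5
Reactants: 7 enone δ-lactone acid (3-oxo-1,16-diene 19→20 δ-lactone 7-acid)
Product: 9 ketol δ-lactone acid (2β-hydroxy-3-oxo-16-ene 19→20 δ-lactone 7-acid), via dipotassium enolate 8 (not isolated)
Conditions: K[HB(s-Bu)3] (K-Selectride, 2.2 equiv), THF, −78 °C; Davis oxaziridine (1.5 equiv), −78 → −40 °C; 1 M HCl to pH 3
Reagents that add atoms: Davis oxaziridine (trans-2-(phenylsulfonyl)-3-phenyloxaziridine), O=S(=O)(c1ccccc1)N1OC1c1ccccc1
Why: Conjugate (1,4) hydride reduction of the β‑unsubstituted enone gives the C2=C3 enolate regiospecifically, and Davis enolate hydroxylation occurs on the exo β‑face (the α‑face of C2 lies under the lactone bridge) to give the equatorial 2β‑OH, which is also the thermodynamic epimer of this enolisable centre.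

Step 6
Reactants: 9 ketol δ-lactone acid (2β-hydroxy-3-oxo-16-ene 19→20 δ-lactone 7-acid)
Product: 10 target diol δ-lactone acid (2β,3β-dihydroxy-16-ene 19→20 δ-lactone 7-acid)
Conditions: K[HB(s-Bu)3] (K-Selectride, 3.5 equiv), THF, −78 → −50 °C; cold quench with 1 M HCl to pH 3
Reagents that add atoms: none
Why: Bulky‑hydride reduction of the 4,4‑disubstituted 3‑ketone by equatorial attack gives the axial 3β‑alcohol, as in 3‑oxogibberellin → 3β‑hydroxygibberellin reductions, and the cold quench prevents retro‑aldol epimerisation at C3.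

**Compound list**
1 | 13‑deoxygibberellic acid: 3β‑hydroxy‑20‑norgibberella‑1,16‑diene‑7,19‑dioic acid 19→10α γ‑lactone (7‑CO2H free) | C=C1C[C@]23C[C@H]1CC[C@H]2[C@]12OC(=O)[C@](C)([C@@H](O)C=C1)[C@H]2[C@@H]3C(=O)O | starting material
2 | iso‑lactone of 1: 1(10),16‑diene, 19→2α γ‑lactone, 3β‑OH, 7‑CO2H | C=C1C[C@]23C[C@H]1CC[C@H]2C1=C[C@H]4OC(=O)[C@](C)([C@H]4O)[C@H]1[C@@H]3C(=O)O | intermediate
3 | 2α,3β‑dihydroxy‑20‑norgibberella‑1(10),16‑diene‑7,19‑dioic acid | C=C1C[C@]23C[C@H]1CC[C@H]2C1=C[C@@H](O)[C@H](O)[C@@](C)(C(=O)O)[C@H]1[C@@H]3C(=O)O | intermediate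
4 | 1α,10α‑methano (C20 bridges C1 and C10 on the α‑face)‑2α,3β‑dihydroxy‑16‑ene‑7,19‑dioic acid | C=C1C[C@]23C[C@H]1CC[C@H]2[C@@]14C[C@H]4[C@@H](O)[C@H](O)[C@@](C)(C(=O)O)[C@H]1[C@@H]3C(=O)O | intermediate
5 | 1α,10α‑methano‑3β‑hydroxy‑16‑ene, 19→2α γ‑lactone, 7‑CO2H | C=C1C[C@]23C[C@H]1CC[C@H]2[C@@]14C[C@H]4[C@H]5OC(=O)[C@](C)([C@H]5O)[C@H]1[C@@H]3C(=O)O | intermediate
6 | 1α,10α‑methano‑3‑oxo‑16‑ene, 19→2α γ‑lactone, 7‑CO2H | C=C1C[C@]23C[C@H]1CC[C@H]2[C@@]14C[C@H]4[C@H]5OC(=O)[C@](C)(C5=O)[C@H]1[C@@H]3C(=O)O | intermediate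
7 | 3‑oxo‑1,16‑diene, 19→20 δ‑lactone (C20 α on C10), 7‑CO2H | C=C1C[C@]23C[C@H]1CC[C@H]2[C@]12COC(=O)[C@](C)(C(=O)C=C1)[C@H]2[C@@H]3C(=O)O | intermediate
8 | dipotassium salt of the 2‑en‑3‑olate 7‑carboxylate of the 19→20 δ‑lactone | C=C1C[C@]23C[C@H]1CC[C@H]2[C@]12COC(=O)[C@](C)(C([O-])=CC1)[C@H]2[C@@H]3C(=O)[O-].[K+].[K+] | intermediate
9 | 2β‑hydroxy‑3‑oxo‑16‑ene, 19→20 δ‑lactone, 7‑CO2H | C=C1C[C@]23C[C@H]1CC[C@H]2[C@]12COC(=O)[C@](C)(C(=O)[C@@H](O)C1)[C@H]2[C@@H]3C(=O)O | intermediate
10 | 2β,3β,20‑trihydroxygibberell‑16‑ene‑7,19‑dioic acid 19,20‑lactone (2β,3β‑dihydroxy‑16‑ene, 19→20 δ‑lactone, 7‑CO2H) | C=C1C[C@]23C[C@H]1CC[C@H]2[C@]12COC(=O)[C@](C)([C@@H](O)[C@@H](O)C1)[C@H]2[C@@H]3C(=O)O | target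

**Step count and risks**
Total steps: 6. Longest linear sequence: 6.

Most likely to fail:

Step 4 (the proposed acyloxy shift). The array may not react at a useful temperature, the transient β‑keto carboxylate of the iodide‑relay pathway may decarboxylate, or the 2β‑iodo ketone may be reduced by iodide. The fallback uses known chemistry, sets out from 4 and comes back at 7. Both hydroxyls of 4 are oxidised with Dess–Martin periodinane (CH2Cl2, 0 °C) to the cyclopropyl 2,3‑diketone diacid F1, a β‑keto acid that is used at once. Me3SiI with Et3N (CH2Cl2, −20 → 0 °C, then aqueous work‑up) opens the now carbonyl‑conjugated cyclopropane by the known iodide ring opening of cyclopropyl ketones. Iodide attacks in SN2 fashion, so only the CH2 carbon C20 reacts, and the C1–C20 bond breaks to give the 20‑iodo diosphenol diacid F2. Cs2CO3 in DMF (40 °C) closes the ring by intramolecular alkylation of the 1,3‑diaxial 19‑carboxylate to give the diosphenol δ‑lactone F3. PhNTf2/Et3N/DMAP converts F3 into the enol triflate F4, and Pd(OAc)2/PPh3 with HCO2H/Et3N (DMF, 60 °C) hydrogenolyses the triflate to 7.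

Step 2 (directed cyclopropanation on the unprotected diol diacid). The zinc carboxylates may be poorly soluble, or excess carbenoid may attack the 16‑ene. The fallback sets out from 3 and comes back at 4. The two acids are alkylated with allyl bromide/Cs2CO3 (DMF) to the diallyl ester F5. A samarium carbenoid (Sm metal, HgCl2 cat., ICH2Cl, THF, −78 → 20 °C), which cyclopropanates only allylic alcohols, gives the cyclopropane diallyl ester F6. The zerovalent palladium complex Pd(PPh3)4 with morpholine (THF, 20 °C) removes both allyl groups to return 4.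

Step 6 (C3 configuration). Axial attack would give the equatorial 3α‑epimer. The fallback sets out from 9 and comes back at 10 directly; it makes no new compound, none F0. Substrate control by a stoichiometric bulky hydride is replaced by enzyme control: a ketoreductase panel (NADPH, glucose/glucose dehydrogenase recycling, pH 7 phosphate buffer, 30 °C) is screened and the enzyme that delivers hydride to the α‑face of C3 is kept.

**Further compounds**
F1 | step 4 | 1α,10α‑methano‑2,3‑dioxo‑16‑ene‑7,19‑dioic acid | C=C1C[C@]23C[C@H]1CC[C@H]2[C@@]14C[C@H]4C(=O)C(=O)[C@@](C)(C(=O)O)[C@H]1[C@@H]3C(=O)O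
F2 | step 4 | 2‑hydroxy‑20‑iodo‑3‑oxo‑1,16‑diene‑7,19‑dioic acid (20‑iodo diosphenol, CH2I α on C10) | C=C1C[C@]23C[C@H]1CC[C@H]2[C@]1(CI)C=C(O)C(=O)[C@@](C)(C(=O)O)[C@H]1[C@@H]3C(=O)O
F3 | step 4 | 2‑hydroxy‑3‑oxo‑1,16‑diene 19→20 δ‑lactone 7‑acid (diosphenol) | C=C1C[C@]23C[C@H]1CC[C@H]2[C@]12COC(=O)[C@](C)(C(=O)C(O)=C1)[C@H]2[C@@H]3C(=O)O
F4 | step 4 | 2‑(trifluoromethanesulfonyloxy)‑3‑oxo‑1,16‑diene 19→20 δ‑lactone 7‑acid | C=C1C[C@]23C[C@H]1CC[C@H]2[C@]12COC(=O)[C@](C)(C(=O)C(OS(=O)(=O)C(F)(F)F)=C1)[C@H]2[C@@H]3C(=O)O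
F5 | step 2 | diallyl 2α,3β‑dihydroxy‑1(10),16‑diene‑7,19‑dioate | C=C1C[C@]23C[C@H]1CC[C@H]2C1=C[C@@H](O)[C@H](O)[C@@](C)(C(=O)OCC=C)[C@H]1[C@@H]3C(=O)OCC=C
F6 | step 2 | diallyl 1α,10α‑methano‑2α,3β‑dihydroxy‑16‑ene‑7,19‑dioate | C=C1C[C@]23C[C@H]1CC[C@H]2[C@@]14C[C@H]4[C@@H](O)[C@H](O)[C@@](C)(C(=O)OCC=C)[C@H]1[C@@H]3C(=O)OCC=C
F0 | step 6 | none | none
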